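## Structural features

The target is a 1,4-naphthoquinone in which a benzenoid ring A and a quinonoid ring B share the C4a–C8a bond. Ring A carries methoxy groups at C5, C6 and C8 and its only hydrogen at C7. Ring B carries the C1 and C4 carbonyls, an acidic enolic hydroxyl at C2 (a vinylogous carboxylic acid) and a three-carbon chain at C3. The chain holds the only stereocentre, the (S)-configured acetoxy-bearing carbon; it is one CH2 group away from the ring and has no stereogenic neighbour, so it can come from the chiral pool and need only be protected from inversion or elimination. The fragile points are the secondary acetate (lost under the aqueous base that frees a C2 oxygen), the 2-hydroxyquinone (easily O-alkylated or O-acylated), the electron-rich ring A, and the free carbinol, which can close a dihydrofuran ring onto C2 while C2 is still an electrophilic vinylogous ester. The real difficulty is regiochemical: both rings are unsymmetrical, and the isomer with ring A turned round is a different compound that no tautomerism can interconvert. The key step exploits two facts: C5(O)–C6(O)=C7(H)–C8(O) of ring A is the chain of a 1,3,4-trioxygenated butadiene whose C8 end is at the carboxylic acid oxidation level, and C4a=C8a is the unsubstituted edge of a 2-methoxy-3-alkyl-1,4-benzoquinone.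

## Logic of the disconnections

19 to 17: the acyl–oxygen bond of the side-chain ester is cut. The ester cannot survive the base that frees the C2 hydroxyl, so it is installed last. This removes the only base-labile group from every earlier intermediate. The forward step must leave an acyl group on the carbinol only; this is done by acylating both hydroxyls to 18 and hydrolysing the far more labile enol ester in the same flask.

17 to 16: the O–Si bond of the side chain is cut. The carbinol must stay masked while C2 is an electrophilic vinylogous ester, and through the oxidation and the cycloaddition. One protecting group therefore serves from step 2 to step 9. Its removal must not re-etherify the vinylogous acid, which calls for a fluoride source in a non-alcoholic solvent.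

16 to 15: the C2 oxygen is traced back to a methyl ether (the C2–OCH3 bond is exchanged at C2). The methoxy group is needed earlier as the donor that steers the cycloaddition, and it leaves 15 without an acidic proton. The forward step must pick one of four methyl ethers; only the C2 ether is a vinylogous ester open to addition–elimination.

15 to 14: the O–CH3 bond at C8 is cut. The carbon that becomes C8 leaves the ring-forming step as a phenol. The forward step must methylate a chelated peri-hydroxyl without base strong enough to touch the vinylogous ester or the silyl ether.

14 to 6 and 11: the C4a–C5 and C8–C8a bonds are cut, which removes ring A. This is the cut with the largest gain: 11 supplies all three ring A oxygens and the C7 hydrogen in the correct order, and 6 supplies ring B with the stereocentre. The forward step must bond the nucleophilic terminus of 11 to C4a and not to C8a. It must also aromatize ring A with an oxidation while keeping the C5 methoxy group. A halogen on the carbon of 6 that becomes C8a would make the aromatization redox-neutral. However, electrophilic halogenation of 5 would place it on the other ring carbon (para to the central methoxy group), where it would oppose the methoxy control. The unhalogenated 6 is therefore kept, and the halogenated variant is held in reserve.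

6 to 5 to 4: the two quinone carbonyls are traced back to the para pair of aryl methyl ethers, and the silyl ether to the free carbinol. The arene form is what the carbon–carbon bond formation needs. The oxidation must choose the para pair over the adjacent pair and spare the silyl ether.

4 to 1 and 2: the aryl–CH2 bond is cut. The aryl carbon lies between two methoxy groups, the natural site of directed lithiation, and 2 delivers the stereocentre ready-made. The forward step must attack only the CH2 carbon of 2.

11 to 9 to 7: the O–Si bond and then the enol ether C–O bond at the central carbon are cut. This is the standard route to vinylketene silyl acetals. The forward step must deprotonate the CH2 group remote from the ester, not add to the ester.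

## Other disconnections considered

Alternative 1: The cut removes three ring B bonds at once (C1–C2, C3–C4 and C4–C4a). Ring B would be assembled in a Dötz benzannulation from three parts: the aryl(methoxy)carbene complex A1 of zerovalent chromium, (CO)5Cr=C(OCH3)Ar with Ar = 2,4,5-trimethoxyphenyl and made with Cr(CO)6; the terminal alkyne A2; and one carbonyl ligand. The product is the 4-methoxy-1-naphthol A3.
- In its favour: the orientation of ring A relative to the chain is fixed by connectivity (the larger alkyne substituent ends up next to the carbon derived from CO). On this point it is better than the chosen plan, where the orientation rests on an electronic bias. The acetate is carried from the start, so no protecting-group exchange is needed, which is also better.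
- Against it here: A3 has hydrogen, not oxygen, at C2. After oxidation to the quinone A4 that oxygen must still be introduced, for example by alkaline epoxidation and ring opening, which endangers the acetate. The oxidation of A3 must select ring B although ring A holds a para-dimethoxy pair. Cr(CO)6 is consumed in stoichiometric amount, and ortho-methoxyaryl carbene complexes are prone to chelation and to cyclobutenone or indene formation.
- Comparison: a metal-templated three-component assembly stands against a thermal cycloaddition. The step counts are about equal, and the stereocentre comes from the same epoxide in both. The chosen plan is preferred because all ring oxygens arrive at the right oxidation level in one step and no late C–H oxygenation is needed.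

Alternative 2: Only C3–C4 is cut. NaOCH3 would open the enol lactone A5 (either alkene geometry) to a methyl ester and the enolate of a 1,2-diketone. The enolate carbon is then acylated by the ester in a Dieckmann-type closure, giving the hydroxyquinone A6, which is identical in structure with 16.
- In its favour: the key step delivers the free C2 hydroxyl directly, so the C8 methylation and the hydrolysis at C2 are not needed; this is better. The positions of hydroxyl and chain are fixed by connectivity, also better. As an ionic acyl transfer it is mechanistically more secure than the cycloaddition of an untried diene.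
- Against it here: the precursor of A5 needs a benzene ring with three methoxy groups and two adjacent, different acyl carbons, and an alkylidene unit made from a β-silyloxy carbonyl partner that eliminates easily. These regiocontrolled aromatic steps outnumber the steps saved.
- Comparison: the regiochemical problem is not solved but moved into the arene synthesis. The endgame is shorter, the whole route longer, and the stereocentre source is equal.

Alternative 3: C1–C2 and C2–C3 are cut, so that C2 is a single inserted carbon. Dichlorocarbene from CCl3CO2Na would add to the enol ether double bond of the indenyl silyl ether A7. Opening of the dichlorocyclopropane with loss of chloride and the silyl group expands the five-membered ring to the 2-chloro-1-naphthol A8.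
- In its favour: the C1 oxygen is fixed by the position of the former ketone, so the ring orientation is unambiguous, which is better. The chlorine is a latent C2 hydroxyl, equal in function to the C2 methoxy group of the chosen plan.
- Against it here: C4 arrives as C–H, so A8 must be oxidized to the quinone in the presence of the electron-rich, para-dimethoxylated ring A. The chiral chain must be attached next to a ketone with a β-oxygenated electrophile, a poor substitution partner.
- Comparison: ring B is built one carbon at a time after ring A, against ring A in one step with its oxygens. The step count is clearly higher (about thirteen operations), and the stereocentre source is equal.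

Key step: step 6

Assumption: 1, 2 (in high enantiomeric purity) and 7 are bought, and LiN(iPr)2 is used as a commercial solution. The ring-fusion, C5 and C8 configurations of 12 are left open because all four centres become sp2 carbons in the same flask.

## Route

Step 1
Reactants: 1 1,2,4-trimethoxybenzene; 2 (S)-propylene oxide [(2S)-2-methyloxirane]
Product: 4 (2S)-1-(2,3,6-trimethoxyphenyl)propan-2-ol, via aryllithium 3 (not isolated)
Conditions: n-BuLi, THF, 0 °C to rt; then 2, BF3·OEt2, −78 °C; H2O
Reagents that add atoms: none
Why: Directed ortho-lithiation takes place at the ring carbon flanked by two methoxy groups, and the BF3-activated epoxide is opened by SN2 attack at its CH2 carbon, so the stereocentre of 2 is not involved and appears unchanged as (S) in 4.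

Step 2
Reactants: 4 (2S)-1-(2,3,6-trimethoxyphenyl)propan-2-ol
Product: 5 tert-butyl(dimethyl){[(2S)-1-(2,3,6-trimethoxyphenyl)propan-2-yl]oxy}silane
Conditions: TBSCl, imidazole, DMF, rt
Reagents that add atoms: tert-butyldimethylsilyl chloride, CC(C)(C)[Si](C)(C)Cl
Why: Standard silylation of a secondary alcohol; the silyl ether should tolerate the later cycloaddition, the neutral methylation and dilute aqueous NaOH, and it keeps the carbinol away from C2.

Step 3
Reactants: 5 tert-butyl(dimethyl){[(2S)-1-(2,3,6-trimethoxyphenyl)propan-2-yl]oxy}silane
Product: 6 2-methoxy-3-[(2S)-2-(tert-butyldimethylsilyloxy)propyl]-1,4-benzoquinone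
Conditions: (NH4)2Ce(NO3)6, MeCN/H2O, 0 °C, short reaction time
Reagents that add atoms: water, O
Why: Oxidative demethylation of a 1,4-dimethoxyarene by tetravalent cerium gives the para-quinone; the para pair of methoxy groups is consumed and the flanked third methoxy group remains as the vinylogous ester, while a brief reaction at 0 °C should spare the secondary silyl ether.

Step 4
Reactants: 7 methyl 4-methoxy-3-oxobutanoate
Product: 9 methyl (2E)-3,4-dimethoxybut-2-enoate, via ketal 8 (not isolated)
Conditions: HC(OCH3)3, MeOH, H2SO4 (cat.), rt; then distillation
Reagents that add atoms: trimethyl orthoformate, COC(OC)OC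
Why: Acid-catalysed ketalization of the β-keto ester followed by loss of methanol is the usual enol etherification of acetoacetates; the conjugated (E) ester is expected, with the CH2OCH3 group cis to the ester as the next step requires.

Step 5
Reactants: 9 methyl (2E)-3,4-dimethoxybut-2-enoate
Product: 11 1,3,4-trimethoxy-1-(trimethylsilyloxy)buta-1,3-diene (mixture of double-bond isomers), via lithium dienolate 10 (not isolated)
Conditions: LiN(iPr)2, THF, −78 °C; then TMSCl, −78 °C to rt; filtration under Ar, used crude
Reagents that add atoms: chlorotrimethylsilane, C[Si](C)(C)Cl
Why: Deprotonation of a β-alkoxy enoate at the γ-carbon gives the extended ester enolate, which is silylated on oxygen to the vinylketene silyl acetal, as in the preparation of 1,3-dimethoxy-1-(trimethylsilyloxy)buta-1,3-diene.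

Step 6
Reactants: 6 2-methoxy-3-[(2S)-2-(tert-butyldimethylsilyloxy)propyl]-1,4-benzoquinone; 11 1,3,4-trimethoxy-1-(trimethylsilyloxy)buta-1,3-diene
Product: 14 8-hydroxy-2,5,6-trimethoxy-3-[(2S)-2-(tert-butyldimethylsilyloxy)propyl]-1,4-naphthoquinone, via cycloadduct 12 (not isolated), via naphthalene-1,4,8-triol 13 (not isolated)
Conditions: 11 (2 equiv), CH2Cl2, −40 °C to rt, Ar; then SiO2, air, rt
Reagents that add atoms: none
Why: The silyl ketene acetal end of 11 makes its CH(OCH3) carbon strongly nucleophilic; this carbon bonds first to C4a of 6 in an asynchronous [4+2] cycloaddition of normal electron demand and the ketal carbon then closes onto C8a, the closest known reaction type being the Diels–Alder annulation of benzoquinones with 1-alkoxy-1-silyloxybuta-1,3-dienes followed by aromatization. Ring A is closed as a six-membered carbocycle by intermolecular formation of the C4a–C5 and C8–C8a bonds across the unsubstituted quinone edge, and the tetrasubstituted, donor-bearing C2=C3 bond is inert. The regioselectivity that the step needs is secured by the C2 methoxy group, which turns the C4 carbonyl into a vinylogous ester so that only the C1 carbonyl activates the dienophile and its β-carbon, C4a, is the electrophilic site. On silica gel the mixed silyl methyl ketal of 12 collapses and the hydrogens at C8a, C5 and C4a move to oxygen, giving 13, which air oxidizes to the quinone 14. The same deactivation of the C4 carbonyl makes C4a–H the least acidic ring hydrogen of 12, which should hold back the unwanted β-elimination of the C5 methoxy group. The four stereocentres of 12 (C4a, C5, C8, C8a) are transient and end as sp2 carbons, so no stereocontrol is needed and the geometry of 11 does not matter, while the (S) centre of the chain is remote and not enolizable. The silyl ether, the vinylogous ester and the aryl methyl ethers should be inert to these neutral conditions.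

Step 7
Reactants: 14 8-hydroxy-2,5,6-trimethoxy-3-[(2S)-2-(tert-butyldimethylsilyloxy)propyl]-1,4-naphthoquinone
Product: 15 2,5,6,8-tetramethoxy-3-[(2S)-2-(tert-butyldimethylsilyloxy)propyl]-1,4-naphthoquinone
Conditions: CH3I, Ag2O, CHCl3, 40 °C, dark
Reagents that add atoms: iodomethane, CI
Why: O-Methylation of a hydrogen-bonded peri-hydroxyl with CH3I and Ag2O is the standard neutral method for chelated quinone phenols; without a soluble strong base the vinylogous ester and the silyl ether stay intact.

Step 8
Reactants: 15 2,5,6,8-tetramethoxy-3-[(2S)-2-(tert-butyldimethylsilyloxy)propyl]-1,4-naphthoquinone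
Product: 16 2-hydroxy-5,6,8-trimethoxy-3-[(2S)-2-(tert-butyldimethylsilyloxy)propyl]-1,4-naphthoquinone
Conditions: NaOH (aq., dilute), THF, rt; then 1 M HCl
Reagents that add atoms: sodium hydroxide, [Na+].[OH-]
Why: Hydroxide adds to C2 and expels methoxide (addition–elimination at a vinylogous ester); the product is at once deprotonated to a delocalized anion that resists further attack, and the aryl methyl ethers and the silyl ether are not affected by dilute base at rt.

Step 9
Reactants: 16 2-hydroxy-5,6,8-trimethoxy-3-[(2S)-2-(tert-butyldimethylsilyloxy)propyl]-1,4-naphthoquinone
Product: 17 2-hydroxy-3-[(2S)-2-hydroxypropyl]-5,6,8-trimethoxy-1,4-naphthoquinone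
Conditions: HF (aq.), MeCN, 0 °C to rt
Reagents that add atoms: none
Why: Fluoride-driven cleavage of the Si–O bond under mildly acidic conditions in a non-alcoholic solvent avoids etherification of the vinylogous acid; C2 is no longer an electrophilic vinylogous ester, so the freed carbinol has nothing to cyclize onto, and the C–O bond of the stereocentre is not broken.

Step 10
Reactants: 17 2-hydroxy-3-[(2S)-2-hydroxypropyl]-5,6,8-trimethoxy-1,4-naphthoquinone
Product: 19 3-[(2S)-2-acetoxypropyl]-2-hydroxy-5,6,8-trimethoxy-1,4-naphthoquinone, via diacetate 18 (not isolated)
Conditions: Ac2O, pyridine, DMAP (cat.), CH2Cl2, 0 °C to rt; then NaHCO3 (aq.), THF, rt; 1 M HCl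
Reagents that add atoms: acetic anhydride, CC(=O)OC(C)=O
Why: Nucleophilic-catalysed acetylation esterifies both hydroxyls; the enol acetate of 18 is a vinylogous mixed anhydride that bicarbonate hydrolyses at rt, while the secondary alkyl acetate is stable, and acylation on oxygen retains the (S) configuration.

## Compound list

1 | 1,2,4-trimethoxybenzene | COc1ccc(OC)c(OC)c1 | starting material
2 | (S)-propylene oxide, (2S)-2-methyloxirane | C[C@H]1CO1 | starting material
3 | (2,3,6-trimethoxyphenyl)lithium | [Li]c1c(OC)ccc(OC)c1OC | intermediate (not isolated)
4 | (2S)-1-(2,3,6-trimethoxyphenyl)propan-2-ol | COc1ccc(OC)c(C[C@H](C)O)c1OC | intermediate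
5 | tert-butyl(dimethyl){[(2S)-1-(2,3,6-trimethoxyphenyl)propan-2-yl]oxy}silane | COc1ccc(OC)c(C[C@H](C)O[Si](C)(C)C(C)(C)C)c1OC | intermediate
6 | 2-methoxy-3-[(2S)-2-(tert-butyldimethylsilyloxy)propyl]-1,4-benzoquinone | COC1=C(C[C@H](C)O[Si](C)(C)C(C)(C)C)C(=O)C=CC1=O | intermediate
7 | methyl 4-methoxy-3-oxobutanoate | COCC(=O)CC(=O)OC | starting material
8 | methyl 3,3,4-trimethoxybutanoate | COCC(OC)(OC)CC(=O)OC | intermediate (not isolated)
9 | methyl (2E)-3,4-dimethoxybut-2-enoate | COC/C(OC)=C\C(=O)OC | intermediate
10 | lithium 1,3,4-trimethoxybuta-1,3-dien-1-olate | [Li+].[O-]C(OC)=CC(OC)=COC | intermediate (not isolated)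
11 | 1,3,4-trimethoxy-1-(trimethylsilyloxy)buta-1,3-diene, mixture of double-bond isomers | COC=C(OC)C=C(OC)O[Si](C)(C)C | intermediate
12 | 2,5,6,8-tetramethoxy-3-[(2S)-2-(tert-butyldimethylsilyloxy)propyl]-8-(trimethylsilyloxy)-4a,5,8,8a-tetrahydronaphthalene-1,4-dione, cis ring fusion, mixture of diastereomers | COC1C(OC)=CC(OC)(O[Si](C)(C)C)C2C1C(=O)C(C[C@H](C)O[Si](C)(C)C(C)(C)C)=C(OC)C2=O | intermediate (not isolated)
13 | 2,5,6-trimethoxy-3-[(2S)-2-(tert-butyldimethylsilyloxy)propyl]naphthalene-1,4,8-triol | COc1cc(O)c2c(O)c(OC)c(C[C@H](C)O[Si](C)(C)C(C)(C)C)c(O)c2c1OC | intermediate (not isolated)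
14 | 8-hydroxy-2,5,6-trimethoxy-3-[(2S)-2-(tert-butyldimethylsilyloxy)propyl]-1,4-naphthoquinone | COc1cc(O)c2c(c1OC)C(=O)C(C[C@H](C)O[Si](C)(C)C(C)(C)C)=C(OC)C2=O | intermediate
15 | 2,5,6,8-tetramethoxy-3-[(2S)-2-(tert-butyldimethylsilyloxy)propyl]-1,4-naphthoquinone | COc1cc(OC)c2c(c1OC)C(=O)C(C[C@H](C)O[Si](C)(C)C(C)(C)C)=C(OC)C2=O | intermediate
16 | 2-hydroxy-5,6,8-trimethoxy-3-[(2S)-2-(tert-butyldimethylsilyloxy)propyl]-1,4-naphthoquinone | COc1cc(OC)c2c(c1OC)C(=O)C(C[C@H](C)O[Si](C)(C)C(C)(C)C)=C(O)C2=O | intermediate
17 | 2-hydroxy-3-[(2S)-2-hydroxypropyl]-5,6,8-trimethoxy-1,4-naphthoquinone | COc1cc(OC)c2c(c1OC)C(=O)C(C[C@H](C)O)=C(O)C2=O | intermediate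
18 | 2-acetoxy-3-[(2S)-2-acetoxypropyl]-5,6,8-trimethoxy-1,4-naphthoquinone | COc1cc(OC)c2c(c1OC)C(=O)C(C[C@H](C)OC(C)=O)=C(OC(C)=O)C2=O | intermediate (not isolated)
19 | 3-[(2S)-2-acetoxypropyl]-2-hydroxy-5,6,8-trimethoxy-1,4-naphthoquinone | COc1cc(OC)c2c(c1OC)C(=O)C(C[C@H](C)OC(C)=O)=C(O)C2=O | target

## Step count and least certain steps

Total step count: 10. Longest linear sequence: 8 steps (steps 1, 2, 3, 6, 7, 8, 9, 10); steps 4 and 5 form the two-step branch to 11.

Step 6 (key step). Three processes may spoil it.
- Methanol may be lost across C4a–C5 (β-elimination toward the C4 carbonyl) before tautomerization. This would aromatize ring A without any oxidant but at the cost of the C5 oxygen.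
- The regioselectivity may erode if the methoxy bias is not strong enough.
- The isomer of 11 whose terminal methoxy group points inward may cycloadd slowly, leaving Michael-type addition without ring closure or hydrolysis of the diene.

The fallback makes the aromatization redox-neutral and reinforces the regiochemistry with a leaving group. It sets out from 6 and comes back at 14. Bromine would be added to the unsubstituted double bond of 6 (Br2, CH2Cl2, −20 °C) to give the trans-dibromide F1. Et3N at low temperature should then remove the more acidic hydrogen next to the C1 carbonyl and expel the bromide from the neighbouring carbon, leaving the 6-bromoquinone F2 with bromine on the carbon that becomes C8a. Acidic dehydrobromination is avoided because enolization toward the vinylogous ester carbonyl would leave the halogen on the other carbon. F2 and 11 would give the bromo cycloadduct F3, in which the nucleophilic diene terminus again bonds to the unsubstituted carbon. F3 can only lose hydrogen bromide across C4a–C8a (bromide being the better leaving group) and then methanol from the C8 ketal with the C5 hydrogen. This gives the 8-trimethylsilyloxy quinone F4, which silica gel desilylates to 14. No oxidant is needed and the C5 methoxy group cannot be lost.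

Step 5. Deprotonation may be incomplete or be accompanied by Claisen-type self-condensation of the ester, and the trimethylsilyl ketene acetal may hydrolyse during isolation. The fallback replaces it by a more robust, isolable silyl acetal. It sets out from 9 and comes back at 14. LiN(iPr)2 and TBSCl with a polar cosolvent would give the tert-butyldimethylsilyl diene F5. Under the conditions of step 6, F5 and 6 would pass through the cycloadduct F6 and the silylated hydroquinone F7 to the 8-silyloxy quinone F8. K2CO3 in dry MeOH would then cleave the aryl silyl ether of F8 selectively over the secondary alkyl silyl ether, giving 14.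

Step 1. The doubly chelated, hindered aryllithium may open the epoxide sluggishly, and the Lewis acid may divert the epoxide by fluoride opening or rearrangement. The fallback builds the chain first and sets the stereocentre afterwards. It sets out from 1 (through 3) and comes back at 4. Allylation of 3 with allyl bromide (CuI catalysis) would give the allylarene F9. Tsuji–Wacker oxidation (PdCl2 cat., CuCl, O2, DMF/H2O) would give the arylacetone F10. Reduction of F10 with an (S)-selective alcohol dehydrogenase and cofactor recycling would give 4.

Step 3. The silyl ether may be lost in the acidic aqueous medium, and oxidation of the adjacent methoxy pair to an ortho-quinone may compete. The fallback reverses the order of protection and oxidation. It sets out from 4 and comes back at 6. Oxidation of 4 with (NH4)2Ce(NO3)6 would give the hydroxyquinone F11, which would be silylated with TBSOTf and 2,6-lutidine at −78 °C.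

Step 8. Hydroxide may attack ring A carbons that carry peri methoxy groups, or the base may degrade the electron-rich quinone or loosen the silyl ether. The fallback changes the mechanism from addition–elimination at C2 to SN2 attack on the methyl group. It sets out from 15 and comes back at 16. LiCl in DMF with heating would demethylate the vinylogous ester, the most activated of the four methyl ethers. This fallback makes no new compound (F0).

## Further compounds

F1 | step 6 | 5,6-dibromo-2-methoxy-3-[(2S)-2-(tert-butyldimethylsilyloxy)propyl]cyclohex-2-ene-1,4-dione (trans, mixture of diastereomers) | COC1=C(C[C@H](C)O[Si](C)(C)C(C)(C)C)C(=O)C(Br)C(Br)C1=O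
F2 | step 6 | 6-bromo-2-methoxy-3-[(2S)-2-(tert-butyldimethylsilyloxy)propyl]-1,4-benzoquinone | COC1=C(C[C@H](C)O[Si](C)(C)C(C)(C)C)C(=O)C=C(Br)C1=O
F3 | step 6 | 8a-bromo-2,5,6,8-tetramethoxy-3-[(2S)-2-(tert-butyldimethylsilyloxy)propyl]-8-(trimethylsilyloxy)-4a,5,8,8a-tetrahydronaphthalene-1,4-dione | COC1C(OC)=CC(OC)(O[Si](C)(C)C)C2(Br)C1C(=O)C(C[C@H](C)O[Si](C)(C)C(C)(C)C)=C(OC)C2=O
F4 | step 6 | 2,5,6-trimethoxy-3-[(2S)-2-(tert-butyldimethylsilyloxy)propyl]-8-(trimethylsilyloxy)-1,4-naphthoquinone | COc1cc(O[Si](C)(C)C)c2c(c1OC)C(=O)C(C[C@H](C)O[Si](C)(C)C(C)(C)C)=C(OC)C2=O
F5 | step 5 | 1-(tert-butyldimethylsilyloxy)-1,3,4-trimethoxybuta-1,3-diene | COC=C(OC)C=C(OC)O[Si](C)(C)C(C)(C)C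
F6 | step 5 | 8-(tert-butyldimethylsilyloxy)-2,5,6,8-tetramethoxy-3-[(2S)-2-(tert-butyldimethylsilyloxy)propyl]-4a,5,8,8a-tetrahydronaphthalene-1,4-dione | COC1C(OC)=CC(OC)(O[Si](C)(C)C(C)(C)C)C2C1C(=O)C(C[C@H](C)O[Si](C)(C)C(C)(C)C)=C(OC)C2=O
F7 | step 5 | 8-(tert-butyldimethylsilyloxy)-2,5,6-trimethoxy-3-[(2S)-2-(tert-butyldimethylsilyloxy)propyl]naphthalene-1,4-diol | COc1cc(O[Si](C)(C)C(C)(C)C)c2c(O)c(OC)c(C[C@H](C)O[Si](C)(C)C(C)(C)C)c(O)c2c1OC
F8 | step 5 | 8-(tert-butyldimethylsilyloxy)-2,5,6-trimethoxy-3-[(2S)-2-(tert-butyldimethylsilyloxy)propyl]-1,4-naphthoquinone | COc1cc(O[Si](C)(C)C(C)(C)C)c2c(c1OC)C(=O)C(C[C@H](C)O[Si](C)(C)C(C)(C)C)=C(OC)C2=O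
F9 | step 1 | 1,2,4-trimethoxy-3-(prop-2-en-1-yl)benzene | COc1ccc(OC)c(CC=C)c1OC
F10 | step 1 | 1-(2,3,6-trimethoxyphenyl)propan-2-one | COc1ccc(OC)c(CC(C)=O)c1OC
F11 | step 3 | 2-[(2S)-2-hydroxypropyl]-3-methoxy-1,4-benzoquinone | COC1=C(C[C@H](C)O)C(=O)C=CC1=O
F0 | step 8 | none | none
A1 | alternative 1 | pentacarbonyl[methoxy(2,4,5-trimethoxyphenyl)methylidene]chromium | COC(=[Cr](=C=O)(=C=O)(=C=O)(=C=O)=C=O)c1cc(OC)c(OC)cc1OC
A2 | alternative 1 | (2S)-pent-4-yn-2-yl acetate | C#CC[C@H](C)OC(C)=O
A3 | alternative 1 | (2S)-1-(1-hydroxy-4,5,7,8-tetramethoxynaphthalen-2-yl)propan-2-yl acetate | COc1cc(OC)c2c(OC)cc(C[C@H](C)OC(C)=O)c(O)c2c1OC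
A4 | alternative 1 | 3-[(2S)-2-acetoxypropyl]-5,6,8-trimethoxy-1,4-naphthoquinone | COc1cc(OC)c2c(c1OC)C(=O)C(C[C@H](C)OC(C)=O)=CC2=O
A5 | alternative 2 | 3-[(3S)-3-(tert-butyldimethylsilyloxy)butylidene]-5,7,8-trimethoxyisochromane-1,4-dione | COc1cc(OC)c2c(c1OC)C(=O)OC(=CC[C@H](C)O[Si](C)(C)C(C)(C)C)C2=O
A6 | alternative 2 | 2-hydroxy-3-[(2S)-2-(tert-butyldimethylsilyloxy)propyl]-5,6,8-trimethoxy-1,4-naphthoquinone | COc1cc(OC)c2c(c1OC)C(=O)C(C[C@H](C)O[Si](C)(C)C(C)(C)C)=C(O)C2=O
A7 | alternative 3 | 2-[(2S)-2-(tert-butyldimethylsilyloxy)propyl]-4,6,7-trimethoxy-3-(trimethylsilyloxy)-1H-indene | COc1cc(OC)c2c(c1OC)CC(C[C@H](C)O[Si](C)(C)C(C)(C)C)=C2O[Si](C)(C)C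
A8 | alternative 3 | 2-chloro-3-[(2S)-2-(tert-butyldimethylsilyloxy)propyl]-5,6,8-trimethoxynaphthalen-1-ol | COc1cc(OC)c2c(O)c(Cl)c(C[C@H](C)O[Si](C)(C)C(C)(C)C)cc2c1OC
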